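**Retrosynthetic overview**
1. Locants used throughout: ten-membered ring C1 (exocyclic-methylene carbon, a ketone until step 18) → C2 → C3 → C4 (ring-fusion CH) → C5 (ring-fusion C–CH3) → C6 → C7 → C8 (CH with the acrylate arm) → C9 → C10 (CH with prenyl); the cyclobutane is C4, C11 (CH2), C12 (CH–isopropenyl), C5.
2. Key disconnection: bonds C4–C11 and C5–C12, formed together by Lewis acid-promoted [2+2] cycloaddition of isopropenylketene 19 (from acid chloride 18; it brings all five carbons of the C11/C12/isopropenyl unit) to the ring olefin of macrocyclic ketone 17. The C11 carbonyl is a temporary activating group, removed in steps 16–17.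
3. Enabling feature: the E-configured trisubstituted C4=C5 double bond (C4–H, C5–CH3) inside the ten-membered ring. It is electron-rich and strained, polarised so that C5 takes the positive charge (C4 to the ketene C=O carbon, C5 to the substituted ketene carbon), open only on its peripheral face, and its E geometry maps directly onto the trans ring fusion.
4. 17 ← ring closure C2–C3 (β-keto ester enolate on allylic chloride, 15) ← open chain 11 ← copper-catalysed asymmetric conjugate addition joining enoate 9 (from geraniol, carries the E olefin) and Grignard reagent 10 (C10 centre from enzymatic desymmetrisation).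
5. Ring order: ten-membered ring (step 13), then cyclobutane (step 15). Endgame: C11 deoxygenation, C1 methylenation, allyl → prenyl, α-methylenation of the ester arm.

Key step: step 15

Assumption 1: the lipase is taken to acetylate the hydroxymethyl arm that gives (R)-3; if the other arm reacts, silylation, deacetylation and bromination in that order lead to the same bromide 6.
Assumption 2: (R)-Tol-BINAP is taken to give the 8S sense in step 8; otherwise the antipodal ligand is used.
Assumption 3: the C8 and C10 substituents are taken to bias 17 towards the ring conformer whose exposed olefin face leads to the (4S,5S) adduct 20; this is the least secure stereochemical prediction and is covered by the fallback for step 15.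

Step 1
Reactants: 1 diethyl 2-(prop-2-en-1-yl)propanedioate
Product: 2 2-(prop-2-en-1-yl)propane-1,3-diol
Conditions: LiAlH4, THF, 0 °C → reflux; aq. NaOH work-up
Reagents that add atoms: none
Why: LiAlH4 reduces both ester groups to primary alcohols (hydride reduction of esters) and leaves the isolated terminal alkene untouched.

Step 2
Reactants: 2 2-(prop-2-en-1-yl)propane-1,3-diol
Product: 3 (2R)-2-(hydroxymethyl)pent-4-en-1-yl acetate
Conditions: lipase PS (Burkholderia cepacia), vinyl acetate, t-BuOMe, rt
Reagents that add atoms: vinyl acetate, CC(=O)OC=C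
Why: Lipase-catalysed transesterification with the irreversible acyl donor vinyl acetate differentiates the two enantiotopic hydroxymethyl groups of the prochiral diol (enzymatic desymmetrisation) and so sets the stereocentre that becomes C10.

Step 3
Reactants: 3 (2R)-2-(hydroxymethyl)pent-4-en-1-yl acetate
Product: 4 (2S)-2-(bromomethyl)pent-4-en-1-yl acetate
Conditions: CBr4, PPh3, CH2Cl2, 0 °C
Reagents that add atoms: tetrabromomethane, BrC(Br)(Br)Br
Why: Appel bromination of the free primary alcohol under neutral conditions, run at once so that 1,3-acyl migration cannot racemise the monoacetate; the stereocentre is not touched.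

Step 4
Reactants: 4 (2S)-2-(bromomethyl)pent-4-en-1-yl acetate
Product: 5 (2S)-2-(bromomethyl)pent-4-en-1-ol
Conditions: TsOH·H2O (cat.), MeOH, 40 °C
Reagents that add atoms: none
Why: Acid-catalysed transesterification with methanol removes the acetate, and the bromo alcohol formed has no means of exchanging its two arms.

Step 5
Reactants: 5 (2S)-2-(bromomethyl)pent-4-en-1-ol
Product: 6 {[(2S)-2-(bromomethyl)pent-4-en-1-yl]oxy}(tert-butyl)dimethylsilane
Conditions: TBSCl, imidazole, DMF, rt
Reagents that add atoms: tert-butyldimethylsilyl chloride, CC(C)(C)[Si](C)(C)Cl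
Why: Standard silylation of the primary alcohol; with bromide already in place no second hydroxyl exists that could allow silyl migration and erosion of the stereocentre.

Step 6
Reactants: 7 geraniol
Product: 8 tert-butyl{[(2E)-3,7-dimethylocta-2,6-dien-1-yl]oxy}dimethylsilane
Conditions: TBSCl, imidazole, CH2Cl2, rt
Reagents that add atoms: tert-butyldimethylsilyl chloride, CC(C)(C)[Si](C)(C)Cl
Why: Silylation masks the primary allylic alcohol against the Grignard step and leaves the E olefin (future C4=C5) unchanged.

Step 7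
Reactants: 8 tert-butyl{[(2E)-3,7-dimethylocta-2,6-dien-1-yl]oxy}dimethylsilane
Product: 9 methyl (2E,6E)-8-{[tert-butyl(dimethyl)silyl]oxy}-6-methylocta-2,6-dienoate
Conditions: methyl acrylate, second-generation Grubbs catalyst (H2IMes)(PCy3)Cl2Ru=CHPh (cat.), CH2Cl2, 40 °C
Reagents that add atoms: methyl acrylate, C=CC(=O)OC
Why: Olefin cross-metathesis exchanges the unhindered isopropylidene terminus with methyl acrylate (isobutene lost) to give the E-enoate, while the more hindered allylic-ether olefin does not enter the catalytic cycle.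

Step 8
Reactants: 6 {[(2S)-2-(bromomethyl)pent-4-en-1-yl]oxy}(tert-butyl)dimethylsilane; 9 methyl (2E,6E)-8-{[tert-butyl(dimethyl)silyl]oxy}-6-methylocta-2,6-dienoate
Product: 11 methyl (3S,6E)-8-{[tert-butyl(dimethyl)silyl]oxy}-3-[(2R)-2-({[tert-butyl(dimethyl)silyl]oxy}methyl)pent-4-en-1-yl]-6-methyloct-6-enoate, via Grignard reagent 10 (not isolated)
Conditions: Mg, THF, rt; then 9, CuI (cat.), (R)-Tol-BINAP (cat.), t-BuOMe, −40 °C; aq. NH4Cl
Reagents that add atoms: none
Why: Copper-catalysed asymmetric conjugate addition of the Grignard reagent to the (E)-α,β-unsaturated methyl ester joins the two fragments, and the C8 stereocentre is set by the chiral CuI/Tol-BINAP complex (catalyst control) independently of the remote C10 centre.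

Step 9
Reactants: 11 bis-silyl ether ester
Product: 12 methyl (3S,6E)-8-hydroxy-3-[(2R)-2-(hydroxymethyl)pent-4-en-1-yl]-6-methyloct-6-enoate
Conditions: TBAF, THF, 0 °C → rt
Reagents that add atoms: none
Why: Fluoride cleaves both silyl ethers, and the methyl ester is stable to these conditions.

Step 10
Reactants: 12 diol ester
Product: 13 methyl (3S,6E)-8-chloro-3-[(2R)-2-(hydroxymethyl)pent-4-en-1-yl]-6-methyloct-6-enoate
Conditions: NCS, Me2S, CH2Cl2, −20 → 0 °C
Reagents that add atoms: N-chlorosuccinimide, ClN1C(=O)CCC1=O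
Why: Corey–Kim chlorination converts the allylic alcohol into the chloride by SN2 collapse of its alkoxysulfonium salt with retention of the E geometry, and is selective for allylic over saturated primary alcohols.

Step 11
Reactants: 13 chloro alcohol
Product: 14 methyl (3S,6E)-8-chloro-3-[(2R)-2-formylpent-4-en-1-yl]-6-methyloct-6-enoate
Conditions: Dess–Martin periodinane, CH2Cl2, 0 °C → rt
Reagents that add atoms: none
Why: Dess–Martin oxidation gives the aldehyde under non-basic conditions that neither epimerise the α-centre C10 nor disturb the allylic chloride.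

Step 12
Reactants: 14 chloro aldehyde
Product: 15 ethyl (4R)-4-[(2S,5E)-7-chloro-2-(2-methoxy-2-oxoethyl)-5-methylhept-5-en-1-yl]-3-oxohept-6-enoate
Conditions: ethyl diazoacetate, SnCl2 (cat.), CH2Cl2, rt
Reagents that add atoms: ethyl diazoacetate, [N-]=[N+]=CC(=O)OCC
Why: Roskamp reaction: SnCl2-catalysed addition of the diazo ester to the aldehyde, 1,2-hydride shift and loss of N2 give the β-keto ester (C1 ketone plus C2) under neutral conditions that spare C10 and the allylic chloride.

Step 13
Reactants: 15 chloro β-keto ester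
Product: 16 ethyl (4E,8S,10R)-10-allyl-8-(2-methoxy-2-oxoethyl)-5-methyl-1-oxocyclodec-4-ene-2-carboxylate (C2 epimers)
Conditions: Cs2CO3, MeCN, 70 °C, slow addition of 15 (high dilution)
Reagents that add atoms: none
Why: Intramolecular SN2 C-alkylation of the caesium β-keto ester enolate by the primary allylic chloride closes the ten-membered ring (C2–C3 bond) without touching the E geometry of C4=C5; the new C2 centre is uncontrolled and is removed in the next step.

Step 14
Reactants: 16 macrocyclic β-keto ester
Product: 17 (4E,8S,10R)-10-allyl-8-(2-methoxy-2-oxoethyl)-5-methylcyclodec-4-en-1-one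
Conditions: LiCl, H2O, DMSO, 140 °C
Reagents that add atoms: none
Why: Krapcho dealkoxycarbonylation (chloride-mediated de-ethylation and decarboxylation of the β-keto ester) removes the activating ester under near-neutral conditions that leave the simple methyl ester and the C10 centre in place.

Step 15
Reactants: 17 (4E,8S,10R)-10-allyl-8-(2-methoxy-2-oxoethyl)-5-methylcyclodec-4-en-1-one; 18 3-methylbut-2-enoyl chloride
Product: 20 methyl 2-[(4S,5S,8S,10R,12R)-10-allyl-5-methyl-1,11-dioxo-12-(prop-1-en-2-yl)bicyclo[8.2.0]dodecan-8-yl]acetate (locants of the overview), via isopropenylketene 19 (not isolated)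
Conditions: 18, Et3N, CH2Cl2, 0 °C (19 generated); then 17 and EtAlCl2 (3.5 equiv), −78 °C; aq. KNaC4H4O6
Reagents that add atoms: none
Why: Et3N dehydrochlorinates 18 by vinylogous deprotonation to isopropenylketene 19, whose EtAlCl2 complex is attacked at the ketene carbonyl carbon by C4 of the strained (E)-C4=C5 bond while the aluminium enolate carbon closes on the developing tertiary centre C5 in a concerted, asynchronous [π2s+π2a] process, so that C4–C11 and C5–C12 form in one operation. The closest known reaction type is the Lewis acid-promoted ketene–alkene [2+2] cycloaddition of ketenes generated in situ with unactivated trisubstituted alkenes, together with the [2+2] chemistry of vinylketenes made from α,β-unsaturated acid chlorides. The four-membered ring is closed by intermolecular cycloaddition across the ring olefin (second bond by 4-exo-type collapse at C5), and the ten-membered ring is not altered. C4 and C5 follow stereospecifically from the E geometry (C3 and C6 trans, hence the trans ring fusion), their absolute sense from attack on the only exposed, peripheral olefin face of the conformer that keeps the C8 and C10 side chains pseudo-equatorial (macrocyclic stereocontrol), and C12 is an epimerisable α-centre that should settle with the isopropenyl group pseudo-equatorial, trans to C6 and cis to the C5 methyl. The step needs regioselectivity (secured by the Markovnikov polarisation of the trisubstituted olefin), chemoselectivity over the allyl group, ketone and ester (secured by the much higher nucleophilicity of the trisubstituted olefin and by excess Lewis acid, which is why the prenyl group and both 1,1-disubstituted alkenes are installed later) and facial selectivity (secured by the ring conformation).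

Step 16
Reactants: 20 cyclobutanone
Product: 21 C11 (4-methylbenzenesulfonyl)hydrazone of 20
Conditions: TsNHNH2 (1.05 equiv), MeOH, rt
Reagents that add atoms: 4-methylbenzenesulfonohydrazide, Cc1ccc(cc1)S(=O)(=O)NN
Why: Tosylhydrazone condensation occurs at the strained, accessible cyclobutanone carbonyl, whereas the C1 ketone of the ten-membered ring, disfavoured by transannular strain in its tetrahedral adduct and shielded by the C10 branch, should not react with one equivalent.

Step 17
Reactants: 21 tosylhydrazone
Product: 23 methyl 2-[(4R,5S,8S,10R,12R)-10-allyl-5-methyl-1-oxo-12-(prop-1-en-2-yl)bicyclo[8.2.0]dodecan-8-yl]acetate, via N-borylhydrazine 22 (not isolated)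
Conditions: catecholborane, CHCl3, 0 °C; then NaOAc·3H2O, reflux
Reagents that add atoms: none
Why: Caglioti-type tosylhydrazone reduction in its catecholborane form: hydride adds to C=N at 0 °C to give 22, and acetate-induced loss of sulfinate and N2 leaves C11 as CH2 without touching the C1 ketone, the ester or the alkenes.

Step 18
Reactants: 23 bicyclic ketone
Product: 24 methyl 2-[(4R,5S,8S,10R,12R)-10-allyl-5-methyl-1-methylidene-12-(prop-1-en-2-yl)bicyclo[8.2.0]dodecan-8-yl]acetate
Conditions: CH2Br2, Zn, TiCl4, THF (reagent formed first); then 23, CH2Cl2, 0 °C → rt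
Reagents that add atoms: dibromomethane, BrCBr
Why: Takai–Lombardo methylenation with the non-basic CH2Br2/Zn/TiCl4 reagent converts the hindered C1 ketone into the exocyclic methylene without enolising C10 and without attacking the ester.

Step 19
Reactants: 24 allyl triene ester
Product: 25 methyl 2-[(4R,5S,8S,10S,12R)-5-methyl-1-methylidene-10-(3-methylbut-2-en-1-yl)-12-(prop-1-en-2-yl)bicyclo[8.2.0]dodecan-8-yl]acetate
Conditions: 2-methylbut-2-ene, second-generation Grubbs catalyst (cat.), CH2Cl2, 40 °C
Reagents that add atoms: 2-methylbut-2-ene, CC=C(C)C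
Why: Olefin cross-metathesis with 2-methylbut-2-ene turns the monosubstituted allyl alkene into the prenyl group, while the two 1,1-disubstituted alkenes are too hindered to compete.

Step 20
Reactants: 25 prenyl ester
Product: 27 methyl 3-(dimethylamino)-2-[(4R,5S,8S,10S,12R)-5-methyl-1-methylidene-10-(3-methylbut-2-en-1-yl)-12-(prop-1-en-2-yl)bicyclo[8.2.0]dodecan-8-yl]propanoate, via lithium ester enolate 26 (not isolated)
Conditions: LiN(i-Pr)2, THF, −78 °C; then CH2=NMe2+ I−, −78 °C → rt
Reagents that add atoms: N,N-dimethylmethyleneiminium iodide (Eschenmoser's salt), C=[N+](C)C.[I-]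
Why: The enolate of the only enolisable carbonyl is aminomethylated by Eschenmoser's salt (Mannich reaction); the new α-centre is uncontrolled and becomes sp2 in the next step.

Step 21
Reactants: 27 Mannich base
Product: 29 methyl 2-[(4R,5S,8S,10R,12R)-5-methyl-1-methylidene-10-(3-methylbut-2-en-1-yl)-12-(prop-1-en-2-yl)bicyclo[8.2.0]dodecan-8-yl]prop-2-enoate (target), via trimethylammonium iodide 28 (not isolated)
Conditions: MeI, CH2Cl2/MeOH, rt; then DBU, rt
Reagents that add atoms: none
Why: N-Methylation followed by base-induced β-elimination of trimethylamine from 28 (Hofmann-type E1cB elimination of a Mannich base) unveils the α-methylene ester and should give the target.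

**Compound list**
1 | diethyl 2-(prop-2-en-1-yl)propanedioate | CCOC(=O)C(CC=C)C(=O)OCC | starting material
2 | 2-(prop-2-en-1-yl)propane-1,3-diol | OCC(CO)CC=C | intermediate
3 | (2R)-2-(hydroxymethyl)pent-4-en-1-yl acetate | OC[C@H](COC(C)=O)CC=C | intermediate
4 | (2S)-2-(bromomethyl)pent-4-en-1-yl acetate | BrC[C@H](COC(C)=O)CC=C | intermediate
5 | (2S)-2-(bromomethyl)pent-4-en-1-ol | BrC[C@H](CO)CC=C | intermediate
6 | {[(2S)-2-(bromomethyl)pent-4-en-1-yl]oxy}(tert-butyl)dimethylsilane | BrC[C@H](CO[Si](C)(C)C(C)(C)C)CC=C | intermediate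
7 | geraniol, (2E)-3,7-dimethylocta-2,6-dien-1-ol | CC(C)=CCC/C(C)=C/CO | starting material
8 | tert-butyl{[(2E)-3,7-dimethylocta-2,6-dien-1-yl]oxy}dimethylsilane | CC(C)=CCC/C(C)=C/CO[Si](C)(C)C(C)(C)C | intermediate
9 | methyl (2E,6E)-8-{[tert-butyl(dimethyl)silyl]oxy}-6-methylocta-2,6-dienoate | COC(=O)/C=C/CC/C(C)=C/CO[Si](C)(C)C(C)(C)C | intermediate
10 | bromo[(2S)-2-({[tert-butyl(dimethyl)silyl]oxy}methyl)pent-4-en-1-yl]magnesium | Br[Mg]C[C@H](CO[Si](C)(C)C(C)(C)C)CC=C | intermediate
11 | methyl (3S,6E)-8-{[tert-butyl(dimethyl)silyl]oxy}-3-[(2R)-2-({[tert-butyl(dimethyl)silyl]oxy}methyl)pent-4-en-1-yl]-6-methyloct-6-enoate | CC(C)(C)[Si](C)(C)OC/C=C(\C)CC[C@H](CC(=O)OC)C[C@H](CO[Si](C)(C)C(C)(C)C)CC=C | intermediate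
12 | methyl (3S,6E)-8-hydroxy-3-[(2R)-2-(hydroxymethyl)pent-4-en-1-yl]-6-methyloct-6-enoate | OC/C=C(\C)CC[C@H](CC(=O)OC)C[C@H](CO)CC=C | intermediate
13 | methyl (3S,6E)-8-chloro-3-[(2R)-2-(hydroxymethyl)pent-4-en-1-yl]-6-methyloct-6-enoate | ClC/C=C(\C)CC[C@H](CC(=O)OC)C[C@H](CO)CC=C | intermediate
14 | methyl (3S,6E)-8-chloro-3-[(2R)-2-formylpent-4-en-1-yl]-6-methyloct-6-enoate | ClC/C=C(\C)CC[C@H](CC(=O)OC)C[C@H](C=O)CC=C | intermediate
15 | ethyl (4R)-4-[(2S,5E)-7-chloro-2-(2-methoxy-2-oxoethyl)-5-methylhept-5-en-1-yl]-3-oxohept-6-enoate | ClC/C=C(\C)CC[C@H](CC(=O)OC)C[C@H](C(=O)CC(=O)OCC)CC=C | intermediate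
16 | ethyl (4E,8S,10R)-10-allyl-8-(2-methoxy-2-oxoethyl)-5-methyl-1-oxocyclodec-4-ene-2-carboxylate (C2 epimers) | O=C1C(C(=O)OCC)C/C=C(\C)CC[C@H](CC(=O)OC)C[C@H]1CC=C | intermediate
17 | (4E,8S,10R)-10-allyl-8-(2-methoxy-2-oxoethyl)-5-methylcyclodec-4-en-1-one | O=C1CC/C=C(\C)CC[C@H](CC(=O)OC)C[C@H]1CC=C | intermediate
18 | 3-methylbut-2-enoyl chloride | CC(C)=CC(Cl)=O | starting material
19 | 3-methylbuta-1,3-dien-1-one (isopropenylketene) | CC(=C)C=C=O | intermediate
20 | methyl 2-[(4S,5S,8S,10R,12R)-10-allyl-5-methyl-1,11-dioxo-12-(prop-1-en-2-yl)bicyclo[8.2.0]dodecan-8-yl]acetate (trans-fused; locants of the overview) | O=C1CC[C@@H]2C(=O)[C@H](C(=C)C)[C@@]2(C)CC[C@H](CC(=O)OC)C[C@H]1CC=C | intermediate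
21 | C11 (4-methylbenzenesulfonyl)hydrazone of 20 | O=C1CC[C@@H]2C(=NNS(=O)(=O)c3ccc(C)cc3)[C@H](C(=C)C)[C@@]2(C)CC[C@H](CC(=O)OC)C[C@H]1CC=C | intermediate
22 | N-(1,3,2-benzodioxaborol-2-yl)-N'-tosylhydrazine at C11 (C11 epimers) | O=C1CC[C@@H]2C(N(NS(=O)(=O)c3ccc(C)cc3)B3Oc4ccccc4O3)[C@H](C(=C)C)[C@@]2(C)CC[C@H](CC(=O)OC)C[C@H]1CC=C | intermediate
23 | methyl 2-[(4R,5S,8S,10R,12R)-10-allyl-5-methyl-1-oxo-12-(prop-1-en-2-yl)bicyclo[8.2.0]dodecan-8-yl]acetate | O=C1CC[C@@H]2C[C@H](C(=C)C)[C@@]2(C)CC[C@H](CC(=O)OC)C[C@H]1CC=C | intermediate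
24 | methyl 2-[(4R,5S,8S,10R,12R)-10-allyl-5-methyl-1-methylidene-12-(prop-1-en-2-yl)bicyclo[8.2.0]dodecan-8-yl]acetate | C=C1CC[C@@H]2C[C@H](C(=C)C)[C@@]2(C)CC[C@H](CC(=O)OC)C[C@H]1CC=C | intermediate
25 | methyl 2-[(4R,5S,8S,10S,12R)-5-methyl-1-methylidene-10-(3-methylbut-2-en-1-yl)-12-(prop-1-en-2-yl)bicyclo[8.2.0]dodecan-8-yl]acetate | C=C1CC[C@@H]2C[C@H](C(=C)C)[C@@]2(C)CC[C@H](CC(=O)OC)C[C@H]1CC=C(C)C | intermediate
26 | lithium enolate of 25 | C=C1CC[C@@H]2C[C@H](C(=C)C)[C@@]2(C)CC[C@H](C=C(O[Li])OC)C[C@H]1CC=C(C)C | intermediate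
27 | methyl 3-(dimethylamino)-2-[(4R,5S,8S,10S,12R)-5-methyl-1-methylidene-10-(3-methylbut-2-en-1-yl)-12-(prop-1-en-2-yl)bicyclo[8.2.0]dodecan-8-yl]propanoate (α-epimers) | C=C1CC[C@@H]2C[C@H](C(=C)C)[C@@]2(C)CC[C@H](C(CN(C)C)C(=O)OC)C[C@H]1CC=C(C)C | intermediate
28 | trimethylammonium iodide of 27 | C=C1CC[C@@H]2C[C@H](C(=C)C)[C@@]2(C)CC[C@H](C(C[N+](C)(C)C)C(=O)OC)C[C@H]1CC=C(C)C.[I-] | intermediate
29 | CNP0314186.1, methyl 2-[(4R,5S,8S,10R,12R)-5-methyl-1-methylidene-10-(3-methylbut-2-en-1-yl)-12-(prop-1-en-2-yl)bicyclo[8.2.0]dodecan-8-yl]prop-2-enoate | C=C1CC[C@@H]2C[C@H](C(=C)C)[C@@]2(C)CC[C@H](C(=C)C(=O)OC)C[C@H]1CC=C(C)C | target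

Total step count: 21. Longest linear sequence: 19 steps (steps 1–5, then 8–21).

**Steps most likely to fail**

Step 15 (key cycloaddition). Dimerisation or oligomerisation of the vinylketene may outrun the cycloaddition, the aluminium Lewis acid may open the 2-alkenylcyclobutanone by 1,3-acyl shift, or the ketene may add to the undesired face of the ring olefin. The fallback sets out from 17 and comes back at 20. 3-Methylbut-3-enoic acid is condensed with (2R,5R)-2,5-dimethylpyrrolidine (EDC·HCl, DMAP, CH2Cl2) to the amide 1-[(2R,5R)-2,5-dimethylpyrrolidin-1-yl]-3-methylbut-3-en-1-one F1. Tf2O and 2,6-di-tert-butyl-4-methylpyridine in 1,2-dichloroethane convert it into the keteniminium triflate F2. This should add thermally (20–60 °C) to the C4=C5 bond of 17 in a keteniminium–olefin [2+2] cycloaddition with the same regiochemistry, without aluminium Lewis acid or free ketene, and with facial selectivity under the control of the C2-symmetric amine (its antipode is used if the other face is required), to give the cyclobutaniminium triflate F3. Hydrolysis with aqueous NaHCO3 gives 20.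

Step 13 (ten-membered ring closure). Intermolecular alkylation to oligomers, or O-alkylation, may outrun closure of the strained ring. The fallback sets out from 14 and comes back at 17. Aldehyde 14 is treated with lithiated methyl phenyl sulfone (PhSO2CH3, n-BuLi, THF, −78 °C) to give the β-hydroxy sulfone F4, and Dess–Martin oxidation gives the β-keto sulfone F5. Its sodium salt (NaH) is cyclised with Pd(PPh3)4/dppe in THF at 65 °C under slow addition, a Tsuji–Trost macrocyclisation in which the π-allylpalladium complex of the allylic chloride is captured at its primary terminus by the soft sulfonyl-stabilised enolate, to give the macrocyclic β-keto sulfone F6. Aluminium amalgam (Al/Hg) in aqueous THF removes the sulfonyl group and gives 17.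

Step 17 (removal of the C11 carbonyl). Hydride may be lost to the C1 ketone, or collapse of the diazene may be incomplete or accompanied by alkene migration. The fallback sets out from 20 and comes back at 23. NaBH4 in MeOH at −78 °C should reduce only the strained cyclobutanone carbonyl to give the cyclobutanol F7. 1,1'-Thiocarbonyldiimidazole (DMAP, CH2Cl2) converts it into the O-cyclobutyl imidazole-1-carbothioate F8. Barton–McCombie deoxygenation (Bu3SnH at high concentration, AIBN, toluene, 80 °C) gives 23.

**Further compounds**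
F1 | step 15 | 1-[(2R,5R)-2,5-dimethylpyrrolidin-1-yl]-3-methylbut-3-en-1-one | C[C@@H]1CC[C@@H](C)N1C(=O)CC(C)=C
F2 | step 15 | (2R,5R)-2,5-dimethyl-1-(3-methylbuta-1,3-dien-1-ylidene)pyrrolidinium triflate (keteniminium salt) | C[C@@H]1CC[C@@H](C)[N+]1=C=CC(C)=C.[O-]S(=O)(=O)C(F)(F)F
F3 | step 15 | C11 cyclobutaniminium triflate corresponding to 20 | O=C1CC[C@@H]2C(=[N+]3[C@H](C)CC[C@H]3C)[C@H](C(=C)C)[C@@]2(C)CC[C@H](CC(=O)OC)C[C@H]1CC=C.[O-]S(=O)(=O)C(F)(F)F
F4 | step 13 | β-hydroxy sulfone from 14 (carbinol epimers) | ClC/C=C(\C)CC[C@H](CC(=O)OC)C[C@H](C(O)CS(=O)(=O)c1ccccc1)CC=C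
F5 | step 13 | β-keto sulfone | ClC/C=C(\C)CC[C@H](CC(=O)OC)C[C@H](C(=O)CS(=O)(=O)c1ccccc1)CC=C
F6 | step 13 | (4E,8S,10R)-10-allyl-8-(2-methoxy-2-oxoethyl)-5-methyl-2-(phenylsulfonyl)cyclodec-4-en-1-one (C2 epimers) | O=C1C(S(=O)(=O)c2ccccc2)C/C=C(\C)CC[C@H](CC(=O)OC)C[C@H]1CC=C
F7 | step 17 | C11 cyclobutanol from 20 (C11 epimers) | O=C1CC[C@@H]2C(O)[C@H](C(=C)C)[C@@]2(C)CC[C@H](CC(=O)OC)C[C@H]1CC=C
F8 | step 17 | O-(C11) 1H-imidazole-1-carbothioate of F7 | O=C1CC[C@@H]2C(OC(=S)n3ccnc3)[C@H](C(=C)C)[C@@]2(C)CC[C@H](CC(=O)OC)C[C@H]1CC=C
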